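**Vitrofolal B (14) by scandium-catalysed ring expansion of an indanone with an aryldiazomethane: synthesis design**

Numbering used in the text: naphthalene core with the aryl group on C1, OH on C2, CHO on C3, OH on C7 and OMe on C8. Ring A is the benzo ring C4a–C8a, ring B is C1–C4. Systematic names in the compound list follow IUPAC numbering.

## The problem

Vitrofolal B (14) is a fully aromatic 1-aryl-2-naphthol with no stereocentre. The task is therefore one of regiochemistry and crowding, and any sp3 centre made on the way only has to be erasable.

Ring B carries three contiguous substituents (aryl on C1, OH on C2, CHO on C3). The C1 aryl group is wedged between the C2 oxygen and the peri methoxy group on C8, so a late biaryl coupling at C1 would have to form a very hindered bond.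

Five oxygens sit on aromatic carbons. Two must end as free phenols (C2, C7) and three as methyl ethers, one of them (C8) directly beside the free C7 hydroxyl. The C7 oxygen therefore needs a protecting group orthogonal to methyl, and the C2 oxygen is best carried as something other than a phenol.

The ortho-hydroxy aldehyde and the electron-rich rings will not tolerate strong oxidants, strong electrophiles or forcing reductions, so the last steps must be mild.

The feature that opens the route is the position of C1. It bears exactly one aryl group and lies between C8a of ring A and the oxygen-bearing C2, which is where a diazo carbon ends up when it inserts into the aryl–carbonyl bond of an indan-1-one. After that insertion C2 is a ketone, C3 is its free α-methylene (ready for formylation), and C1 is an sp3 carbon that loses its hydrogen on aromatization.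

## Retrosynthesis

**14 from 13 (C7 O–benzyl bond).** The C7 hydroxyl is masked as a benzyl ether in 13. A methyl ether could not be told apart from the three that must stay, and a silyl ether would not survive the basic formylation. The benzyl group is removed by neutral hydrogenolysis at the end. The forward step must spare the formyl group.

**13 from 12 (the C1–H and C4–H bonds).** Ring B is taken back to the dihydro level. Compound 12 is a 3-hydroxymethylidene-2-tetralone whose enol tautomer is a 1,4-dihydronaphthalene, so a quinone dehydrogenation should aromatize it easily. Compared with cutting the C1–aryl bond of the naphthalene, this keeps the hindered aryl group on an sp3 carbon until the end and avoids the peri-hindered coupling.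

**12 from 11 (C3–CHO bond).** The formyl carbon is introduced by Claisen condensation of the 2-tetralone 11 with a formate ester. Both α-positions can enolize, but only acylation at the C3 methylene gives a β-dicarbonyl that can be deprotonated again. Acylation at the tertiary C1 is reversible, so the reaction should funnel to C3. Formylating after aromatization would be much harder, because C3 of a 1-substituted 2-naphthol is a poor nucleophile.

**11 from 7 and 10 (bonds C1–C2 and C1–C8a).** This is the strategic cut. Removing the aryl-bearing carbon C1 contracts ring B to the indanone 7 and releases the carbon as the aryldiazomethane 10. Ring A with its two oxygens goes into one piece and the pendant ring into the other, and both new bonds form in one operation. The forward reaction must show aryl migration (not CH2 migration), ketone formation (not epoxide formation) and a single insertion.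

**10 from 9 from 8.** The diazo compound 10 is unstable and is made just before use by dehydrogenation of the hydrazone 9, which comes from the commercial aldehyde 8. An oxidative route at 0 °C is preferred to a thermal one because the electron-rich diazoalkane does not tolerate heat.

**7 from 6 (the acyl–CH2 bond of the indanone).** The five-membered ketone is opened to the 2-vinylbenzaldehyde 6, to be closed by intramolecular hydroacylation. The obvious alternative is Friedel–Crafts cyclization of a 3-arylpropanoic acid. That would close para to the methoxy group and give the 5,6-dioxygenated isomer, not the 6,7-pattern needed. In 6 the aldehyde carbon already sits beside the methoxy-bearing carbon, so the regiochemistry is fixed.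

**6 from 4 and 5 (aryl–vinyl bond).** A Suzuki–Miyaura coupling of the ortho-bromo aldehyde 4 with the vinylboronate 5 installs the two carbons that become C3 and C4 of the target.

**4 from 3 from 2 from 1.** The bromine of 4 is placed para to the benzyloxy group of 3 by electrophilic substitution. Compound 3 arises from commercial 2,3-dihydroxybenzaldehyde (1) by benzylation of the dianion at O-3 (giving 2) and methylation of the remaining chelated phenol. These two steps set the final OH/OMe pattern of ring A.

## Roads not taken

**Alternative 1: ring-closing metathesis to a naphthalenone that enolizes.**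
- Cut: the C3–C4 bond.
- Forward step: the diene A2, an α,α-diaryl ketone carrying an ortho-vinyl group on ring A and a 1,1-disubstituted enone, is closed with the second-generation Grubbs catalyst RuCl2(=CHPh)(PCy3)(H2IMes). Ethylene is lost, and the resulting naphthalen-2(1H)-one tautomerizes to the naphthol A1.
- Merits: ring B arrives aromatic without an oxidant, no diazo compound is handled, and the C3 carbon is already in place. In these respects it is better than the chosen plan.
- Weak points: the difficulty moves into A2, whose crowded diaryl-substituted C1 next to a ketone still has to be assembled. The 1,1-disubstituted electron-poor alkene is a reluctant metathesis partner. After ring closure the silyl ether must be removed and the benzylic alcohol oxidized beside a free, oxidation-prone naphthol before debenzylation.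
- Comparison: the chosen plan offers short access to both partners (five and two steps from cheap aldehydes), formation of the hindered C1 centre during the ring-forming event, and introduction of C3 directly at the aldehyde oxidation level.

**Alternative 2: one-carbon insertion into an indene by dibromocarbene.**
- Cut: C1–C2 and C2–C3, with C2 as the carbene carbon.
- Forward step: dibromocarbene (CHBr3, KOt-Bu) adds to the tetrasubstituted double bond of the indene A4, and the dibromocyclopropane opens with loss of HBr to give the 2-bromonaphthalene A3.
- Merits: this is also a ring expansion from an indane skeleton. It aromatizes as part of the ring expansion and leaves a halogen handle, so it is equal to the chosen plan in building ring B without a cyclization and better in needing no dehydrogenation.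
- Weak points: the carbene must attack a hindered, fully substituted alkene flanked by an aryl group and an acetal. The oxygen at C2 then has to be introduced last, by hydroxylation of a bromide between two ortho substituents. A4 itself needs aryl addition, dehydration and C2 functionalization of an indanone.
- Comparison: the chosen plan has the C2 oxygen in place from the start as the ketone oxygen of 7 and needs no carbon–halogen to carbon–oxygen exchange at the most crowded position.

**Alternative 3: carbene-catalysed crossed benzoin closure, then dehydration.**
- Cut: the C1–C2 bond only.
- Forward step: a triazolium-derived N-heterocyclic carbene with DBU turns the aldehyde of the keto aldehyde A6 into an acyl anion equivalent, which adds to the diaryl ketone to give the tertiary ketol A5.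
- Merits: it forms the same C1–C2 bond as the chosen plan, is metal-free, and puts C1 at the alcohol level, so aromatization after C3 formylation would be a dehydration and not an oxidation. That is an advantage over the DDQ step.
- Weak points: the electrophile is a doubly ortho-substituted, electron-rich diaryl ketone, a poor acceptor for a Breslow intermediate. The enolizable aldehyde can undergo aldol and homo-benzoin reactions under DBU. A6 requires a hindered benzophenone and a propanal chain on the same ring, which costs more steps than 7.
- Comparison: the chosen plan creates two bonds at C1 in one step from simpler pieces and does not depend on nucleophilic attack at a hindered diaryl ketone.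

Key step: step 8

## Route

Remark: 12 is drawn as its chelated (Z)-hydroxymethylidene tautomer, which equilibrates with the 3-formyl ketone and with the 2-hydroxy-1,4-dihydronaphthalene-3-carbaldehyde form. The C1 centre of 11 and 12 is racemic and is erased in step 10.

Step 1
Reactants: 1 2,3-dihydroxybenzaldehyde
Product: 2 3-(benzyloxy)-2-hydroxybenzaldehyde
Conditions: NaH (2.2 equiv), DMSO, rt; then BnBr (1.0 equiv), rt; aq. HCl work-up
Reagents that add atoms: benzyl bromide, BrCc1ccccc1
Why: Williamson etherification of the dianion; the 2-phenoxide is stabilized by conjugation with and chelation to the formyl group, so the more basic 3-phenoxide should be alkylated by the single equivalent of halide.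

Step 2
Reactants: 2 3-(benzyloxy)-2-hydroxybenzaldehyde
Product: 3 3-(benzyloxy)-2-methoxybenzaldehyde
Conditions: MeI, K2CO3, DMF, rt to 40 °C
Reagents that add atoms: iodomethane, CI
Why: Williamson O-methylation of the remaining hydrogen-bonded phenol in a polar aprotic solvent; no other acidic site is present.

Step 3
Reactants: 3 3-(benzyloxy)-2-methoxybenzaldehyde
Product: 4 3-(benzyloxy)-6-bromo-2-methoxybenzaldehyde
Conditions: NBS (1.05 equiv), DMF, rt, dark
Reagents that add atoms: N-bromosuccinimide, O=C1CCC(=O)N1Br
Why: Electrophilic aromatic bromination; the 3-benzyloxy group directs para to C6, while the 2-methoxy group, flanked by two ortho substituents, is twisted out of conjugation and activates C5 only weakly, as is typical of 2,3-dialkoxybenzaldehydes.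

Step 4
Reactants: 4 3-(benzyloxy)-6-bromo-2-methoxybenzaldehyde; 5 vinylboronic acid pinacol ester (2-ethenyl-4,4,5,5-tetramethyl-1,3,2-dioxaborolane)
Product: 6 3-(benzyloxy)-6-ethenyl-2-methoxybenzaldehyde
Conditions: Pd(dppf)Cl2 (3 mol%), K2CO3, 1,4-dioxane/H2O, 85 °C
Reagents that add atoms: none
Why: Suzuki–Miyaura cross-coupling of an aryl bromide activated by the ortho formyl group; aldehyde, benzyl ether and methyl ether are inert to zerovalent palladium and carbonate.

Step 5
Reactants: 6 3-(benzyloxy)-6-ethenyl-2-methoxybenzaldehyde
Product: 7 6-(benzyloxy)-7-methoxy-2,3-dihydro-1H-inden-1-one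
Conditions: [Rh(cod)Cl]2 (2.5 mol%), dppe (5 mol%), AgBF4 (5 mol%), degassed CH2Cl2, rt to 40 °C
Reagents that add atoms: none
Why: Rhodium-catalysed intramolecular alkene hydroacylation of a 2-vinylbenzaldehyde: cationic monovalent rhodium inserts into the formyl C–H bond, the vinyl group inserts into Rh–H to give a six-membered acyl rhodacycle of trivalent rhodium, and C–C reductive elimination gives the five-membered ketone. The chelating diphosphine suppresses decarbonylation, and the carbonyl position next to the methoxy-bearing carbon is fixed by the aldehyde of 6.

Step 6
Reactants: 8 3,4-dimethoxybenzaldehyde (veratraldehyde)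
Product: 9 (E)-[(3,4-dimethoxyphenyl)methylidene]hydrazine
Conditions: N2H4·H2O (10 equiv), EtOH, 0 °C to rt (aldehyde added slowly); used crude
Reagents that add atoms: hydrazine (as the hydrate), NN
Why: Hydrazone condensation; slow addition of the aldehyde to a large excess of hydrazine keeps azine formation down, and the E isomer is the stable one.

Step 7
Reactants: 9 (E)-[(3,4-dimethoxyphenyl)methylidene]hydrazine
Product: 10 4-(diazomethyl)-1,2-dimethoxybenzene (kept as a cold, dried CH2Cl2 solution and used at once)
Conditions: activated MnO2 (excess), Na2SO4, CH2Cl2, 0 °C, dark; cold filtration through Celite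
Reagents that add atoms: none
Why: Dehydrogenation of an N-unsubstituted aldehyde hydrazone to the aryldiazomethane by MnO2, a known oxidation that works at low temperature and so suits an electron-rich, heat-sensitive diazoalkane.

Step 8
Reactants: 7 6-(benzyloxy)-7-methoxy-2,3-dihydro-1H-inden-1-one; 10 4-(diazomethyl)-1,2-dimethoxybenzene
Product: 11 7-(benzyloxy)-1-(3,4-dimethoxyphenyl)-8-methoxy-3,4-dihydronaphthalen-2(1H)-one (racemic)
Conditions: Sc(OTf)3 (10 mol%), CH2Cl2, −78 to −20 °C, slow addition of 10 (about 1.2 equiv)
Reagents that add atoms: none
Why: Sc(OTf)3 binds the indanone carbonyl, plausibly as a six-membered chelate with the neighbouring 7-methoxy oxygen, and the nucleophilic diazo carbon of 10 adds to give a scandium alkoxide–diazonium betaine. The aryl carbon C7a of 7 then shifts to the diazo carbon as N2 leaves, so the new bonds are C1–C2 and C1–C8a of the tetralone. The closest known reactions are the Sc(OTf)3-catalysed homologation of ketones with non-stabilized aryldiazomethanes (a catalytic Tiffeneau–Demjanov-type insertion) and the Lewis acid-promoted conversion of indan-1-ones into 2-tetralones by diazoalkanes. Ring B is not closed by a cyclization; it arises by enlargement of the five-membered ring through a 1,2-aryl shift, so no Baldwin mode applies. The C1 stereocentre is formed without control, 11 is racemic, and the centre disappears in step 10. The step needs aryl migration over CH2 migration, ketone over epoxide formation, and one insertion only. The migrating carbon is ortho to a methoxy group and migrates through a phenonium-like transition state, and Lewis acid catalysis at low temperature favours the 1,2-shift over ring closure of the betaine to an epoxide. Chelation activates 7 selectively, and the product ketone carries a bulky α-aryl group and meets only a small, slowly added excess of 10, which should limit double homologation.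

Step 9
Reactants: 11 7-(benzyloxy)-1-(3,4-dimethoxyphenyl)-8-methoxy-3,4-dihydronaphthalen-2(1H)-one (racemic)
Product: 12 7-(benzyloxy)-1-(3,4-dimethoxyphenyl)-3-[(Z)-hydroxymethylidene]-8-methoxy-3,4-dihydronaphthalen-2(1H)-one (racemic; enol form of the 3-formyl ketone)
Conditions: NaH (3 equiv), HCO2Et (5 equiv), cat. EtOH, THF, 0 °C to rt, under Ar; cold aq. HCl work-up
Reagents that add atoms: ethyl formate, CCOC=O
Why: Crossed Claisen formylation; acylation at the tertiary C1 gives a product that cannot be deprotonated and reverts, whereas acylation at the C3 methylene ends as the stabilized sodium enolate of the β-keto aldehyde, which should drive the equilibrium to C3. Air is excluded because the doubly benzylic C1 enolate is prone to autoxidation.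

Step 10
Reactants: 12 7-(benzyloxy)-1-(3,4-dimethoxyphenyl)-3-[(Z)-hydroxymethylidene]-8-methoxy-3,4-dihydronaphthalen-2(1H)-one (racemic)
Product: 13 6-(benzyloxy)-4-(3,4-dimethoxyphenyl)-3-hydroxy-5-methoxynaphthalene-2-carbaldehyde
Conditions: DDQ (1.05 equiv), 1,4-dioxane, rt
Reagents that add atoms: none
Why: Quinone dehydrogenation; in its enol tautomer 12 is a 1,4-dihydronaphthalene, and hydride abstraction from the doubly benzylic C1–H followed by proton loss from C4 gives the naphthalene with a large gain in aromatic stabilization. A plain benzyl aryl ether and the methoxyarenes are not attacked by one equivalent of DDQ at room temperature.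

Step 11
Reactants: 13 6-(benzyloxy)-4-(3,4-dimethoxyphenyl)-3-hydroxy-5-methoxynaphthalene-2-carbaldehyde
Product: 14 vitrofolal B, 4-(3,4-dimethoxyphenyl)-3,6-dihydroxy-5-methoxynaphthalene-2-carbaldehyde
Conditions: H2 (1 atm), 10% Pd/C, EtOAc, rt, stopped at full conversion
Reagents that add atoms: none
Why: Catalytic hydrogenolysis of the benzyl aryl ether; in a non-protic solvent at atmospheric pressure the hydrogen-bonded ortho-hydroxy aldehyde and the methyl ethers should survive.

## Compound list

1 | 2,3-dihydroxybenzaldehyde | O=Cc1cccc(O)c1O | starting material
2 | 3-(benzyloxy)-2-hydroxybenzaldehyde | O=Cc1cccc(OCc2ccccc2)c1O | intermediate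
3 | 3-(benzyloxy)-2-methoxybenzaldehyde | COc1c(C=O)cccc1OCc1ccccc1 | intermediate
4 | 3-(benzyloxy)-6-bromo-2-methoxybenzaldehyde | COc1c(C=O)c(Br)ccc1OCc1ccccc1 | intermediate
5 | vinylboronic acid pinacol ester (2-ethenyl-4,4,5,5-tetramethyl-1,3,2-dioxaborolane) | C=CB1OC(C)(C)C(C)(C)O1 | starting material
6 | 3-(benzyloxy)-6-ethenyl-2-methoxybenzaldehyde | COc1c(C=O)c(C=C)ccc1OCc1ccccc1 | intermediate
7 | 6-(benzyloxy)-7-methoxy-2,3-dihydro-1H-inden-1-one | O=C1CCc2ccc(OCc3ccccc3)c(OC)c21 | intermediate
8 | 3,4-dimethoxybenzaldehyde | COc1ccc(C=O)cc1OC | starting material
9 | (E)-[(3,4-dimethoxyphenyl)methylidene]hydrazine | COc1ccc(/C=N/N)cc1OC | intermediate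
10 | 4-(diazomethyl)-1,2-dimethoxybenzene | COc1ccc(C=[N+]=[N-])cc1OC | intermediate
11 | 7-(benzyloxy)-1-(3,4-dimethoxyphenyl)-8-methoxy-3,4-dihydronaphthalen-2(1H)-one (racemic) | O=C1CCc2ccc(OCc3ccccc3)c(OC)c2C1c1ccc(OC)c(OC)c1 | intermediate
12 | 7-(benzyloxy)-1-(3,4-dimethoxyphenyl)-3-[(Z)-hydroxymethylidene]-8-methoxy-3,4-dihydronaphthalen-2(1H)-one (racemic) | O/C=C1/Cc2ccc(OCc3ccccc3)c(OC)c2C(c2ccc(OC)c(OC)c2)C1=O | intermediate
13 | 6-(benzyloxy)-4-(3,4-dimethoxyphenyl)-3-hydroxy-5-methoxynaphthalene-2-carbaldehyde | COc1ccc(-c2c(O)c(C=O)cc3ccc(OCc4ccccc4)c(OC)c23)cc1OC | intermediate
14 | vitrofolal B, 4-(3,4-dimethoxyphenyl)-3,6-dihydroxy-5-methoxynaphthalene-2-carbaldehyde | COc1ccc(-c2c(O)c(C=O)cc3ccc(O)c(OC)c23)cc1OC | target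

## Step count and risk assessment

Total step count: 11. Longest linear sequence: 9 steps (steps 1–5 and 8–11 from compound 1). Steps 6 and 7 form a two-step side branch that joins at step 8.

**Step 8 (key step).** The most likely failure is slow addition of the diazo carbon to a conjugated, ortho-alkoxy aryl ketone while the electron-rich diazoalkane decomposes (azine or stilbene formation, protonation). Lesser risks are competing migration of the CH2 group, which would give the 2-aryl-1-tetralone skeleton, and a second insertion into the more electrophilic product ketone.

Fallback, setting out from 7 and returning at 11: Wittig methylenation with Ph3P=CH2 should give 6-(benzyloxy)-7-methoxy-1-methylidene-2,3-dihydro-1H-indene F1. Oxidative ring expansion of the exocyclic alkene with the hypervalent iodine reagent PhI(OH)OTs in methanol (aryl shift in the iodonium adduct, then ketal hydrolysis) should give 7-(benzyloxy)-8-methoxy-3,4-dihydronaphthalen-2(1H)-one F2. Palladium-catalysed α-arylation of F2 at its benzylic C1 with 4-bromo-1,2-dimethoxybenzene (Pd(OAc)2, XPhos, NaOt-Bu, toluene) leads to 11.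

**Step 7.** The diazo compound may be lost during its formation, by condensation with unreacted hydrazone to the azine or by over-oxidation on the oxide surface. Carry-over of hydrazone or water would also bind the scandium catalyst in step 8.

Fallback, setting out from 8 and returning at 10: condensation with tosylhydrazide in methanol gives N'-[(E)-(3,4-dimethoxyphenyl)methylidene]-4-methylbenzenesulfonohydrazide F3. NaOMe converts it into its sodium salt F4. Bamford–Stevens vacuum thermolysis of the dry salt delivers 10 into a cold trap, free of water and hydrazone.

**Step 5.** Decarbonylation of the acyl rhodium hydride (with poisoning of the catalyst as a carbonyl complex) or intermolecular aldehyde–alkene coupling may compete with ring closure, since the formyl group is flanked by two ortho substituents.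

Fallback, setting out from 6 and returning at 7: addition of vinylmagnesium bromide gives 1-[3-(benzyloxy)-6-ethenyl-2-methoxyphenyl]prop-2-en-1-ol F5. Ring-closing metathesis with the second-generation Grubbs catalyst RuCl2(=CHPh)(PCy3)(H2IMes) gives 6-(benzyloxy)-7-methoxy-1H-inden-1-ol F6. Base-mediated 1,3-hydrogen shift (DABCO or Et3N) isomerizes the indenol to 7.

**Step 3.** The electrophile may attack C4 (ortho to the benzyloxy group) or C5 (para to the methoxy group) in competition with C6, giving regioisomers that are hard to separate.

Fallback, setting out from 3 and returning at 4: palladium-catalysed ortho C–H bromination with a transient directing group (Pd(OAc)2, a catalytic anthranilic acid-type amine that forms an imine reversibly, NBS). The imine steers divalent palladium to C6, the only free position ortho to the formyl group, so the regiochemistry no longer depends on the alkoxy groups.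

**Step 9.** Acylation on oxygen or at C1, aldol self-condensation and aerobic oxidation of the doubly benzylic enolate may erode the C3 formylation under strongly basic conditions.

Fallback, setting out from 11 and returning at 12: heating with t-BuOCH(NMe2)2 in toluene, without an added base, should give 7-(benzyloxy)-3-[(E)-(dimethylamino)methylidene]-1-(3,4-dimethoxyphenyl)-8-methoxy-3,4-dihydronaphthalen-2(1H)-one F7. An enaminone can form only at the C3 methylene, since C1 has a single hydrogen. Mild aqueous acid then hydrolyses it to 12.

**Step 11.** Over-reduction of the formyl group (to the benzylic alcohol or the methyl group) may accompany hydrogenolysis on palladium.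

Fallback, setting out from 13 and returning at 14: Lewis acid debenzylation with BCl3 and pentamethylbenzene as cation scavenger in CH2Cl2 at −78 °C. This cleaves the benzyl aryl ether without a reducing agent and leaves the methyl ethers at that temperature.

## Further compounds

F1 | step 8 | 6-(benzyloxy)-7-methoxy-1-methylidene-2,3-dihydro-1H-indene | C=C1CCc2ccc(OCc3ccccc3)c(OC)c21
F2 | step 8 | 7-(benzyloxy)-8-methoxy-3,4-dihydronaphthalen-2(1H)-one | O=C1CCc2ccc(OCc3ccccc3)c(OC)c2C1
F3 | step 7 | N'-[(E)-(3,4-dimethoxyphenyl)methylidene]-4-methylbenzenesulfonohydrazide | COc1ccc(/C=N/NS(=O)(=O)c2ccc(C)cc2)cc1OC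
F4 | step 7 | sodium salt of N'-[(E)-(3,4-dimethoxyphenyl)methylidene]-4-methylbenzenesulfonohydrazide | COc1ccc(/C=N/[N-]S(=O)(=O)c2ccc(C)cc2)cc1OC.[Na+]
F5 | step 5 | 1-[3-(benzyloxy)-6-ethenyl-2-methoxyphenyl]prop-2-en-1-ol (racemic) | C=CC(O)c1c(C=C)ccc(OCc2ccccc2)c1OC
F6 | step 5 | 6-(benzyloxy)-7-methoxy-1H-inden-1-ol (racemic) | OC1C=Cc2ccc(OCc3ccccc3)c(OC)c21
F0 | step 3 | none | none
F7 | step 9 | 7-(benzyloxy)-3-[(E)-(dimethylamino)methylidene]-1-(3,4-dimethoxyphenyl)-8-methoxy-3,4-dihydronaphthalen-2(1H)-one (racemic) | CN(C)/C=C1\Cc2ccc(OCc3ccccc3)c(OC)c2C(c2ccc(OC)c(OC)c2)C1=O
F0 | step 11 | none | none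
A1 | alternative 1 | 7-(benzyloxy)-3-{[(tert-butyldimethylsilyl)oxy]methyl}-1-(3,4-dimethoxyphenyl)-8-methoxynaphthalen-2-ol | CC(C)(C)[Si](C)(C)OCc1cc2ccc(OCc3ccccc3)c(OC)c2c(-c2ccc(OC)c(OC)c2)c1O
A2 | alternative 1 | 1-[3-(benzyloxy)-6-ethenyl-2-methoxyphenyl]-3-{[(tert-butyldimethylsilyl)oxy]methyl}-1-(3,4-dimethoxyphenyl)but-3-en-2-one (racemic) | C=C(CO[Si](C)(C)C(C)(C)C)C(=O)C(c1ccc(OC)c(OC)c1)c1c(C=C)ccc(OCc2ccccc2)c1OC
A3 | alternative 2 | 6-(benzyloxy)-3-bromo-4-(3,4-dimethoxyphenyl)-2-(dimethoxymethyl)-5-methoxynaphthalene | COC(OC)c1cc2ccc(OCc3ccccc3)c(OC)c2c(-c2ccc(OC)c(OC)c2)c1Br
A4 | alternative 2 | 5-(benzyloxy)-3-(3,4-dimethoxyphenyl)-2-(dimethoxymethyl)-4-methoxy-1H-indene | COC(OC)C1=C(c2ccc(OC)c(OC)c2)c2c(OC)c(OCc3ccccc3)ccc2C1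
A5 | alternative 3 | 7-(benzyloxy)-1-(3,4-dimethoxyphenyl)-1-hydroxy-8-methoxy-3,4-dihydronaphthalen-2(1H)-one (racemic) | O=C1CCc2ccc(OCc3ccccc3)c(OC)c2C1(O)c1ccc(OC)c(OC)c1
A6 | alternative 3 | 3-[4-(benzyloxy)-2-(3,4-dimethoxybenzoyl)-3-methoxyphenyl]propanal | O=CCCc1ccc(OCc2ccccc2)c(OC)c1C(=O)c1ccc(OC)c(OC)c1
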